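**Plan**

1. Halimane numbering is used: ring A = C1–C5 and C10 (C4 carries Me and CO2Me), ring B = C5–C10, side chain C11–C15 on C9, β = the face of the C4 ester. The retrosynthesis cuts C11=C12 (Wittig), then C5–H/C1–O (reductive allylic transposition), then C9–C10 and C7–C8 (intramolecular Diels–Alder), then the ester bond C1–O–C11.
2. Enabling feature: C1 (ring A, next to sp2 C10) and C11 (on quaternary C9, ring B) are 1,3-related across C10 and lie on the same face. A γ-lactone C1–O–C11(=O), absent from the target, can therefore tether a tiglate (C8, C9, C11 and both methyls) to a ring A 3-vinylcyclohexenol.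
3. Forward: ring A is made first (asymmetric Diels–Alder, C5 vinylation, C1 reduction). Ring B and the temporary lactone close together in the key cycloaddition. A double-bond shift to Δ5(10) makes the lactone allylic, and Pd/formate opening puts H on C5, the alkene at C1=C10 and frees C11 as CO2H for chain extension with a C12–C15 fragment.
4. Stereochemistry: C4 from the catalyst-controlled first cycloaddition; C1 (temporary) from CBS reduction; C9 and C8 from the tether, the endo mode and the (E)-tiglate geometry; C5 by inversion relative to C1–O in the hydride delivery; C13 from dimethyl (R)-methylsuccinate.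

Key step: step 8

Remark: read from the SMILES, the target is (4S,5R,8R,9S,13S) with 5-H, 4-Me, 8-Me and 9-Me on the α face and CO2Me and C11 on the β face; the (R,R)-TADDOL of step 1 is assumed to be the enantiomer that gives (S)-4 (otherwise its antipode is used).

**Step 1**
Reactants: 1 (E)-3-[(tert-butyldimethylsilyl)oxy]-N,N-dimethylbuta-1,3-dien-1-amine; 2 methacrolein
Product: 4 (S)-1-methyl-4-oxocyclohex-2-ene-1-carbaldehyde, via silyl enol ether cycloadduct 3 (not isolated)
Conditions: (4R,5R)-2,2-dimethyl-α,α,α′,α′-tetra(1-naphthyl)-1,3-dioxolane-4,5-dimethanol (20 mol %), toluene, −80 °C; then AcCl, CH2Cl2, −78 °C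
Reagents that add atoms: none
Why: Hydrogen-bond-catalysed normal-demand Diels–Alder reaction of the 1-amino-3-silyloxy diene with the α-substituted enal should give the "para" cyclohexene, the chiral diol shielding one face of the bound aldehyde so that the quaternary C4 is set, and acylative loss of the amine then unmasks the enone.

**Step 2**
Reactants: 4 (S)-1-methyl-4-oxocyclohex-2-ene-1-carbaldehyde
Product: 5 (S)-1-methyl-4-oxocyclohex-2-ene-1-carboxylic acid
Conditions: NaClO2, NaH2PO4, 2-methylbut-2-ene, t-BuOH/H2O, 0 °C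
Reagents that add atoms: sodium chlorite [Na+].[O-]Cl=O
Why: Pinnick oxidation converts the non-enolisable aldehyde to the acid without touching the enone or the stereocentre.

**Step 3**
Reactants: 5 (S)-1-methyl-4-oxocyclohex-2-ene-1-carboxylic acid
Product: 6 methyl (S)-1-methyl-4-oxocyclohex-2-ene-1-carboxylate
Conditions: TMSCHN2, MeOH/toluene, 0 °C
Reagents that add atoms: (trimethylsilyl)diazomethane C[Si](C)(C)C=[N+]=[N-]
Why: Neutral O-methylation of the acid through the methyldiazonium ion avoids base and heat, which could decarboxylate this vinylogous β-keto acid.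

**Step 4**
Reactants: 6 methyl (S)-1-methyl-4-oxocyclohex-2-ene-1-carboxylate
Product: 7 methyl (1S,2S)-2-ethenyl-1-methyl-4-[(trimethylsilyl)oxy]cyclohex-3-ene-1-carboxylate
Conditions: CH2=CHMgBr, CuBr·SMe2 (10 mol %), TMSCl, HMPA, THF, −78 °C; Et3N quench
Reagents that add atoms: vinylmagnesium bromide C=C[Mg]Br; chlorotrimethylsilane C[Si](C)(C)Cl
Why: Copper-catalysed 1,4-addition accelerated by TMSCl, which traps the enolate regiospecifically as the C1 silyl enol ether; the new C5 centre (vinyl expected anti to the pseudoaxial ester) is erased in step 5.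

**Step 5**
Reactants: 7 methyl (1S,2S)-2-ethenyl-1-methyl-4-[(trimethylsilyl)oxy]cyclohex-3-ene-1-carboxylate
Product: 8 methyl (S)-2-ethenyl-1-methyl-4-oxocyclohex-2-ene-1-carboxylate
Conditions: Pd(OAc)2 (10 mol %), O2 (1 atm), DMSO, 40 °C
Reagents that add atoms: none
Why: Saegusa–Ito dehydrogenation, in which the palladium enolate at C10 can only eliminate the C5 hydride, so the enone returns with the vinyl group on C5 as a conjugated dienone.

**Step 6**
Reactants: 8 methyl (S)-2-ethenyl-1-methyl-4-oxocyclohex-2-ene-1-carboxylate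
Product: 9 methyl (1S,4R)-2-ethenyl-4-hydroxy-1-methylcyclohex-2-ene-1-carboxylate
Conditions: (S)-1-methyl-3,3-diphenyltetrahydro-1H,3H-pyrrolo[1,2-c][1,3,2]oxazaborole (20 mol %), catecholborane, toluene, −78 °C
Reagents that add atoms: none
Why: Corey–Bakshi–Shibata 1,2-reduction with the alkenyl side as the large group should give the (4R)-carbinol, cis to the ester, by reagent control since the remote C4 centre exerts little bias; any trans isomer is separable.

**Step 7**
Reactants: 9 methyl (1S,4R)-2-ethenyl-4-hydroxy-1-methylcyclohex-2-ene-1-carboxylate; 10 tiglic acid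
Product: 11 methyl (1S,4R)-2-ethenyl-1-methyl-4-{[(2E)-2-methylbut-2-enoyl]oxy}cyclohex-2-ene-1-carboxylate
Conditions: DCC, DMAP, CH2Cl2, 0 → 23 °C
Reagents that add atoms: none
Why: Steglich esterification under neutral conditions avoids ionisation of the dienylic alcohol and keeps the (E)-geometry of the tiglate.

**Step 8**
Reactants: 11 methyl (1S,4R)-2-ethenyl-1-methyl-4-{[(2E)-2-methylbut-2-enoyl]oxy}cyclohex-2-ene-1-carboxylate
Product: 12 methyl (2aS,3R,6S,8aR,8bR)-2a,3,6-trimethyl-2-oxo-2a,3,4,6,7,8,8a,8b-octahydro-2H-naphtho[1,8-bc]furan-6-carboxylate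
Conditions: 1,2-dichlorobenzene (0.02 M), BHT (5 mol %), 180 °C, sealed tube
Reagents that add atoms: none
Why: Thermal intramolecular Diels–Alder reaction of normal electron demand (concerted, asynchronous, C7–C8 bond leading), the closest known type being the cycloaddition of alkynoate and acrylate esters of 3-vinylcyclohex-2-enols to decalin γ-lactones. Two rings close in one event: ring B by the [4+2] union C7–C8/C9–C10, and the γ-lactone O–C11(=O)–C9–C10–C1 through the three-atom tether, which permits only the fused regiochemistry (C9 to C10) and only the diene face that bears the pseudoaxial C1–O bond. C10 therefore receives C9 cis to O1 (10α-H), the quaternary C9 is set by the endo orientation of the tether carbonyl (lactone cis-fused to ring B, C11 syn to O1, 9-Me α), and C8 follows stereospecifically from the (E)-tiglate (8-Me cis to 9-Me). The selectivity that must hold is endo over exo: the exo mode would place both dienophile methyl groups over the diene and ring A and would force a trans-fused lactone, while the endo mode keeps the carbonyl over C5 (secondary overlap). In the reactive half-chair O1 is pseudoaxial and the cis C4 ester pseudoequatorial, so the quaternary C4 does not block the β face.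

**Step 9**
Reactants: 12 (tricyclic lactone, C5=C6, 10α-H)
Product: 13 methyl (2aS,3R,6S,8aR)-2a,3,6-trimethyl-2-oxo-2a,3,4,5,6,7,8,8a-octahydro-2H-naphtho[1,8-bc]furan-6-carboxylate
Conditions: p-TsOH·H2O (10 mol %), toluene, 80 °C
Reagents that add atoms: none
Why: Acid-mediated alkene migration through the tertiary C5 cation (protonation at C6, loss of H10) to the thermodynamically favoured tetrasubstituted Δ5(10) isomer makes the C1–O bond allylic and leaves C1, C4, C8 and C9 untouched.

**Step 10**
Reactants: 13 (allylic lactone, C5=C10)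
Product: 14 (1S,2R,4aR,5S)-5-(methoxycarbonyl)-1,2,5-trimethyl-1,2,3,4,4a,5,6,7-octahydronaphthalene-1-carboxylic acid
Conditions: Pd(OAc)2 (5 mol %), n-Bu3P (20 mol %), HCO2H, Et3N, 1,4-dioxane, 80 °C; NaH2PO4 work-up
Reagents that add atoms: none
Why: Tsuji–Mandai formate hydrogenolysis of an allylic carboxylate: zerovalent palladium ionises the lactone anti to the C1–O bond and the hydride of the palladium formate is delivered on the same α face to the more substituted terminus C5, giving the less substituted C1=C10 alkene with H5 trans to C11.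

**Step 11**
Reactants: 14 (C11 acid)
Product: 16 methyl (1S,5S,6R,8aR)-5-formyl-1,5,6-trimethyl-1,2,3,5,6,7,8,8a-octahydronaphthalene-1-carboxylate, via acid chloride 15 (not isolated)
Conditions: 1-chloro-N,N,2-trimethylprop-1-en-1-amine, CH2Cl2, 0 → 23 °C; then LiAlH(Ot-Bu)3, THF, −78 °C
Reagents that add atoms: 1-chloro-N,N,2-trimethylprop-1-en-1-amine CC(C)=C(Cl)N(C)C
Why: The acid chloride forms without release of HCl (so the C1=C10 alkene should not migrate) and the bulky LiAlH(Ot-Bu)3 reduces it only to the neopentyl aldehyde while sparing the methyl ester.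

**Step 12**
Reactants: 17 dimethyl (R)-2-methylbutanedioate
Product: 18 (R)-2-methylbutane-1,4-diol
Conditions: LiAlH4, THF, 0 → 65 °C
Reagents that add atoms: none
Why: Hydride reduction of both esters without enolisation of the stereocentre that becomes C13.

**Step 13**
Reactants: 18 (R)-2-methylbutane-1,4-diol
Product: 19 (R)-4-hydroxy-3-methylbutyl acetate
Conditions: Burkholderia cepacia lipase (Amano PS), vinyl acetate, t-BuOMe, 23 °C
Reagents that add atoms: vinyl acetate CC(=O)OC=C
Why: Lipase-catalysed irreversible transesterification should acylate the less hindered hydroxyl (the future C15–OH), remote from the methyl branch.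

**Step 14**
Reactants: 19 (R)-4-hydroxy-3-methylbutyl acetate
Product: 20 (R)-4-iodo-3-methylbutyl acetate
Conditions: I2, PPh3, imidazole, CH2Cl2, 0 °C
Reagents that add atoms: iodine II
Why: Appel-type iodination (SN2 at the primary carbon) leaves the acetate and the stereocentre untouched.

**Step 15**
Reactants: 20 (R)-4-iodo-3-methylbutyl acetate
Product: 21 [(2R)-4-acetoxy-2-methylbutyl]triphenylphosphonium iodide
Conditions: PPh3, MeCN, 82 °C
Reagents that add atoms: triphenylphosphine c1ccc(cc1)P(c1ccccc1)c1ccccc1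
Why: SN2 quaternisation of the phosphine by the β-branched primary iodide.

**Step 16**
Reactants: 21 [(2R)-4-acetoxy-2-methylbutyl]triphenylphosphonium iodide; 16 (C11 aldehyde)
Product: 23 methyl (1S,5R,6R,8aR)-5-[(1Z,3R)-5-acetoxy-3-methylpent-1-en-1-yl]-1,5,6-trimethyl-1,2,3,5,6,7,8,8a-octahydronaphthalene-1-carboxylate, via phosphonium ylide 22 (not isolated)
Conditions: NaHMDS, THF, −78 °C; then 16, −78 → 23 °C
Reagents that add atoms: none
Why: Wittig olefination of the non-enolisable aldehyde with the unstabilised ylide should give mainly the (Z)-alkene (geometry irrelevant), the phosphonium salt being deprotonated far faster than the acetate at −78 °C.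

**Step 17**
Reactants: 23 (C11=C12 alkene)
Product: 24 methyl (1S,5S,6R,8aR)-5-[(3S)-5-acetoxy-3-methylpentyl]-1,5,6-trimethyl-1,2,3,5,6,7,8,8a-octahydronaphthalene-1-carboxylate
Conditions: 2-nitrobenzenesulfonylhydrazide, Et3N, CH2Cl2, 23 °C
Reagents that add atoms: none
Why: Diimide reduces the disubstituted C11=C12 alkene by concerted syn hydrogen transfer and should leave the hindered trisubstituted C1=C10 alkene and both esters untouched, without the double-bond migration that heterogeneous catalysts can cause.

**Compound list**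

1 | (E)-3-[(tert-butyldimethylsilyl)oxy]-N,N-dimethylbuta-1,3-dien-1-amine | CN(C)/C=C/C(=C)O[Si](C)(C)C(C)(C)C | starting material
2 | methacrolein | CC(=C)C=O | starting material
3 | (1S,2R)-4-[(tert-butyldimethylsilyl)oxy]-2-(dimethylamino)-1-methylcyclohex-3-ene-1-carbaldehyde | O=C[C@@]1(C)CCC(O[Si](C)(C)C(C)(C)C)=C[C@H]1N(C)C | intermediate (not isolated)
4 | (S)-1-methyl-4-oxocyclohex-2-ene-1-carbaldehyde | O=C[C@@]1(C)CCC(=O)C=C1 | intermediate
5 | (S)-1-methyl-4-oxocyclohex-2-ene-1-carboxylic acid | OC(=O)[C@@]1(C)CCC(=O)C=C1 | intermediate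
6 | methyl (S)-1-methyl-4-oxocyclohex-2-ene-1-carboxylate | COC(=O)[C@@]1(C)CCC(=O)C=C1 | intermediate
7 | methyl (1S,2S)-2-ethenyl-1-methyl-4-[(trimethylsilyl)oxy]cyclohex-3-ene-1-carboxylate | COC(=O)[C@@]1(C)CCC(O[Si](C)(C)C)=C[C@@H]1C=C | intermediate
8 | methyl (S)-2-ethenyl-1-methyl-4-oxocyclohex-2-ene-1-carboxylate | COC(=O)[C@@]1(C)CCC(=O)C=C1C=C | intermediate
9 | methyl (1S,4R)-2-ethenyl-4-hydroxy-1-methylcyclohex-2-ene-1-carboxylate | COC(=O)[C@@]1(C)CC[C@@H](O)C=C1C=C | intermediate
10 | tiglic acid, (E)-2-methylbut-2-enoic acid | C/C=C(\C)C(O)=O | starting material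
11 | methyl (1S,4R)-2-ethenyl-1-methyl-4-{[(2E)-2-methylbut-2-enoyl]oxy}cyclohex-2-ene-1-carboxylate | COC(=O)[C@@]1(C)CC[C@@H](OC(=O)/C(C)=C/C)C=C1C=C | intermediate
12 | methyl (2aS,3R,6S,8aR,8bR)-2a,3,6-trimethyl-2-oxo-2a,3,4,6,7,8,8a,8b-octahydro-2H-naphtho[1,8-bc]furan-6-carboxylate (11→1β lactone, C5=C6, 10α-H) | COC(=O)[C@@]1(C)CC[C@H]2OC(=O)[C@@]3(C)[C@H](C)CC=C1[C@@H]23 | intermediate
13 | methyl (2aS,3R,6S,8aR)-2a,3,6-trimethyl-2-oxo-2a,3,4,5,6,7,8,8a-octahydro-2H-naphtho[1,8-bc]furan-6-carboxylate (11→1β lactone, C5=C10) | COC(=O)[C@@]1(C)CC[C@H]2OC(=O)[C@@]3(C)[C@H](C)CCC1=C23 | intermediate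
14 | (1S,2R,4aR,5S)-5-(methoxycarbonyl)-1,2,5-trimethyl-1,2,3,4,4a,5,6,7-octahydronaphthalene-1-carboxylic acid | COC(=O)[C@@]1(C)CCC=C2[C@H]1CC[C@@H](C)[C@]2(C)C(O)=O | intermediate
15 | methyl (1S,5S,6R,8aR)-5-(chlorocarbonyl)-1,5,6-trimethyl-1,2,3,5,6,7,8,8a-octahydronaphthalene-1-carboxylate | COC(=O)[C@@]1(C)CCC=C2[C@H]1CC[C@@H](C)[C@]2(C)C(Cl)=O | intermediate (not isolated)
16 | methyl (1S,5S,6R,8aR)-5-formyl-1,5,6-trimethyl-1,2,3,5,6,7,8,8a-octahydronaphthalene-1-carboxylate | COC(=O)[C@@]1(C)CCC=C2[C@H]1CC[C@@H](C)[C@]2(C)C=O | intermediate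
17 | dimethyl (R)-2-methylbutanedioate | COC(=O)[C@H](C)CC(=O)OC | starting material
18 | (R)-2-methylbutane-1,4-diol | OC[C@H](C)CCO | intermediate
19 | (R)-4-hydroxy-3-methylbutyl acetate | OC[C@H](C)CCOC(C)=O | intermediate
20 | (R)-4-iodo-3-methylbutyl acetate | IC[C@H](C)CCOC(C)=O | intermediate
21 | [(2R)-4-acetoxy-2-methylbutyl]triphenylphosphonium iodide | [I-].c1ccccc1[P+](c1ccccc1)(c1ccccc1)C[C@H](C)CCOC(C)=O | intermediate
22 | [(2R)-4-acetoxy-2-methylbutylidene]triphenylphosphorane | c1ccccc1P(c1ccccc1)(c1ccccc1)=C[C@H](C)CCOC(C)=O | intermediate (not isolated)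
23 | methyl (1S,5R,6R,8aR)-5-[(1Z,3R)-5-acetoxy-3-methylpent-1-en-1-yl]-1,5,6-trimethyl-1,2,3,5,6,7,8,8a-octahydronaphthalene-1-carboxylate | COC(=O)[C@@]1(C)CCC=C2[C@H]1CC[C@@H](C)[C@]2(C)/C=C\[C@H](C)CCOC(C)=O | intermediate
24 | methyl (1S,5S,6R,8aR)-5-[(3S)-5-acetoxy-3-methylpentyl]-1,5,6-trimethyl-1,2,3,5,6,7,8,8a-octahydronaphthalene-1-carboxylate | COC(=O)[C@@]1(C)CCC=C2[C@H]1CC[C@@H](C)[C@]2(C)CC[C@H](C)CCOC(C)=O | target

**Totals**

Total step count: 17. Longest linear sequence: 13 steps (steps 1–11, 16, 17).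

**Steps most likely to fail**

Step 8. The trisubstituted tiglate may add too slowly, so that thermal decomposition of the dienylic ester competes, or the exo mode may intrude and set C9 and C8 with the opposite sense. The fallback sets out from 9 and comes back at 12. Alcohol 9 is esterified with propiolic acid (DCC, CH2Cl2, −20 °C) to the propiolate ester F1. Its cycloaddition (toluene, 110 °C) is faster and has no endo/exo question because the dienophile is an alkyne; it should give the dienyl butenolide F2. Me2CuLi (Et2O, −78 °C) should then add methyl to C8 from the open α face (the side of H10, away from ring A and O1) to give the lithium lactone enolate F3. Methylation of F3 with MeI/HMPA at C9 on the same face, the only one compatible with a cis-fused lactone, returns 12.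

Step 9. The migration may stop short, or the lactone, once allylic, may ionise under acid with elimination to dienes or translocation of the lactone oxygen to C5. The fallback sets out from 12 and comes back at 13 through a base-mediated conjugation instead of a carbocation. Aminolysis of 12 with MeNHOMe·HCl/AlMe3 (CH2Cl2, 0 °C) gives the hydroxy Weinreb amide F4. Dess–Martin oxidation gives the β,γ-unsaturated 1-ketone F5, which DBU conjugates to the Δ5(10) enone F6. NaBH4/CeCl3·7H2O reduction, expected from the α face opposite the amide, gives the 1β allylic alcohol F7, and PPTS in toluene closes the lactone with loss of the amine to return 13.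

Step 10. Ionisation on the α face, which carries the 4- and 9-methyl groups, may be slow; the hydride may go to C1 instead of C5; or β-hydride elimination may give dienes. The fallback sets out from 13 and comes back at 14 by reductive allylic transposition through a diazene. LiOH (THF/H2O, 0 °C) opens the lactone to the lithium hydroxy carboxylate F8, which is alkylated in the same flask with allyl bromide (DMF) to the hydroxy allyl ester F9. Mitsunobu reaction with 2-nitrobenzenesulfonylhydrazide (PPh3, DEAD, THF, −30 °C) inverts C1 and gives the sulfonylhydrazine adduct F10. On warming to 23 °C this loses the sulfinic acid to the allylic diazene F11, whose retro-ene loss of N2 places H on the α face of C5 and gives the transposed allyl ester F12. Pd(PPh3)4/morpholine removes the allyl group to return 14.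

**Further compounds**

F1 | step 8 | methyl (1S,4R)-2-ethenyl-1-methyl-4-(prop-2-ynoyloxy)cyclohex-2-ene-1-carboxylate | COC(=O)[C@@]1(C)CC[C@@H](OC(=O)C#C)C=C1C=C
F2 | step 8 | propiolate cycloadduct, tricyclic butenolide with C8=C9 and C5=C6, 10α-H | COC(=O)[C@@]1(C)CC[C@H]2OC(=O)C3=CCC=C1[C@@H]23
F3 | step 8 | lithium lactone enolate after methyl addition at C8 (8α-Me) | COC(=O)[C@@]1(C)CC[C@H]2OC([O-])=C3[C@H](C)CC=C1[C@@H]23.[Li+]
F4 | step 9 | 1β-hydroxy C11 N-methoxy-N-methylamide, C5=C6, 10α-H | COC(=O)[C@@]1(C)CC[C@@H](O)[C@@H]2C1=CC[C@@H](C)[C@]2(C)C(=O)N(C)OC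
F5 | step 9 | 1-oxo C11 N-methoxy-N-methylamide, C5=C6, 10α-H | COC(=O)[C@@]1(C)CCC(=O)[C@@H]2C1=CC[C@@H](C)[C@]2(C)C(=O)N(C)OC
F6 | step 9 | 1-oxo C11 N-methoxy-N-methylamide, C5=C10 (conjugated enone) | COC(=O)[C@@]1(C)CCC(=O)C2=C1CC[C@@H](C)[C@]2(C)C(=O)N(C)OC
F7 | step 9 | 1β-hydroxy C11 N-methoxy-N-methylamide, C5=C10 | COC(=O)[C@@]1(C)CC[C@@H](O)C2=C1CC[C@@H](C)[C@]2(C)C(=O)N(C)OC
F8 | step 10 | lithium 1β-hydroxy C11 carboxylate, C5=C10 | COC(=O)[C@@]1(C)CC[C@@H](O)C2=C1CC[C@@H](C)[C@]2(C)C([O-])=O.[Li+]
F9 | step 10 | 1β-hydroxy C11 allyl ester, C5=C10 | COC(=O)[C@@]1(C)CC[C@@H](O)C2=C1CC[C@@H](C)[C@]2(C)C(=O)OCC=C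
F10 | step 10 | 1α-[1-(2-nitrobenzenesulfonyl)hydrazinyl] C11 allyl ester, C5=C10 | COC(=O)[C@@]1(C)CC[C@H](N(N)S(=O)(=O)c3ccccc3[N+]([O-])=O)C2=C1CC[C@@H](C)[C@]2(C)C(=O)OCC=C
F11 | step 10 | 1α-diazenyl C11 allyl ester, C5=C10 | COC(=O)[C@@]1(C)CC[C@H](N=N)C2=C1CC[C@@H](C)[C@]2(C)C(=O)OCC=C
F12 | step 10 | C11 allyl ester of 14, C1=C10, 5α-H | COC(=O)[C@@]1(C)CCC=C2[C@H]1CC[C@@H](C)[C@]2(C)C(=O)OCC=C
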